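**Plan**

- Retrosynthesis: after removal of an O-benzyl group, the benzene ring itself is cut at C4a–C5 and C8a–C8. This leaves a 4-methoxy-5,6-dihydropyran-2-one (C1, C8a, C4a, C4, C3, O2 already in place) and one molecule of methyl 3-methoxycrotonate (C5–C6(OMe)–C7–C8).
- The lactone is then cut at C3–C4 and O2–C1 into 12-(benzyloxy)dodecanal and Brassard's diene, the silyl dienolate of the same crotonate. The target is therefore a C12 aldehyde plus two molecules of methyl 3-methoxycrotonate.
- Enabling feature: oxygen sits on alternate carbons (C1, C8, C6 and, latently, C4a). C8(OH)–C7–C6(OMe)–C5 is a β-methoxycrotonate unit whose ester carbon becomes the C8 phenol, and a methoxy group on C4a serves as the leaving group, so the arene forms without an oxidant and with the 6-OMe/8-OH pattern already differentiated.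
- Forward order: lactone ring first (catalytic asymmetric hetero-Diels–Alder), then the benzene ring annulated onto it by an anionic Michael/Dieckmann/elimination cascade, then hydrogenolysis.
- Stereochemistry: the only stereocentre, C3 (R), is set by the Ti/BINOL catalyst in the hetero-Diels–Alder step (attack on the Si face of the aldehyde) and is not touched afterwards.

Key step: step 5

Remark 1: the sense of induction of the Ti/BINOL catalyst is assumed to be that (S)-BINOL gives the 6R lactone; if a Mosher check on 8 shows the opposite, the antipodal ligand is used.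
Remark 2: the ketene acetal geometry drawn for 5, 6 and 9 is the one usually assigned to Brassard's diene and has no bearing on the outcome.
Remark 3: the dienolate of 4 is made as its sodium salt 5 for silylation (step 3) and as its lithium salt 9 for the annulation (step 5); these are different compounds and are numbered separately.

**Route**

Step 1
Reactants: 1 dodecane-1,12-diol
Product: 2 12-(benzyloxy)dodecan-1-ol
Conditions: 1 (3 equiv), NaH (1.0 equiv), BnBr (1.0 equiv), Bu4NI (cat.), THF/DMF, 0 °C to rt
Reagents that add atoms: benzyl bromide, BrCc1ccccc1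
Why: Williamson ether synthesis on the mono-alkoxide, where the excess of diol should keep bis-benzylation low and the unreacted diol is recovered.

Step 2
Reactants: 2 12-(benzyloxy)dodecan-1-ol
Product: 3 12-(benzyloxy)dodecanal
Conditions: TEMPO (10 mol%), PhI(OAc)2 (1.1 equiv), CH2Cl2, rt
Reagents that add atoms: none
Why: TEMPO/hypervalent iodine oxidation of a primary alcohol should stop at the aldehyde and leave the benzyl ether untouched.

Step 3
Reactants: 4 methyl (E)-3-methoxybut-2-enoate
Product: 6 (E)-1,3-dimethoxy-1-(trimethylsilyloxy)buta-1,3-diene (Brassard's diene), via sodium dienolate 5 (not isolated)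
Conditions: NaHMDS (1.1 equiv, 1 M in THF), THF, −78 °C; TMSCl (1.2 equiv), −78 °C to rt; filtration of NaCl under argon; distillation under reduced pressure
Reagents that add atoms: chlorotrimethylsilane, C[Si](C)(C)Cl
Why: γ-deprotonation of the β-methoxy enoate by a hexamethyldisilazide base, as known for the related vinylogous carbonate 2,2,6-trimethyl-1,3-dioxin-4-one, followed by O-silylation of the dienolate (silyl ketene acetal formation), which pulls the deprotonation equilibrium through; the sodium salt is used so that the chloride precipitates and the only co-product is volatile hexamethyldisilazane.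

Step 4
Reactants: 3 12-(benzyloxy)dodecanal; 6 Brassard's diene
Product: 8 (R)-6-[11-(benzyloxy)undecyl]-4-methoxy-5,6-dihydro-2H-pyran-2-one, via silylated aldol adduct 7 (not isolated)
Conditions: 6 (1.5 equiv), Ti(OiPr)4/(S)-BINOL (1:1, 10 mol%), 4 Å MS, toluene, 0 °C; then TFA, CH2Cl2, 0 °C
Reagents that add atoms: none
Why: the Ti(IV)/BINOL-catalysed hetero-Diels–Alder reaction of Brassard's diene with aliphatic aldehydes (Mukaiyama-aldol-type C–C bond formation, then acid-induced lactonisation) is a known one-flask entry to 6-alkyl-4-methoxy-5,6-dihydropyran-2-ones, and C3 of the target is set here by catalyst-controlled attack of the diene CH2 terminus on the Si face of the aldehyde.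

Step 5
Reactants: 8 (R)-6-[11-(benzyloxy)undecyl]-4-methoxy-5,6-dihydro-2H-pyran-2-one; 4 methyl (E)-3-methoxybut-2-enoate
Product: 11 (R)-3-[11-(benzyloxy)undecyl]-8-hydroxy-6-methoxyisochroman-1-one, via lithium dienolate 9 (not isolated), via dienyl lactone 10 (not isolated)
Conditions: 4 (2.5 equiv), LDA (2.6 equiv, commercial solution), THF, −78 °C; then 8, −78 °C to rt; 1 M HCl quench
Reagents that add atoms: none
Why: Proposed new method: the γ-carbon of lithium dienolate 9 should add 1,4 to C4 of the vinylogous carbonate 8 and expel methoxide to give 10, whose doubly vinylogous CH2 is deprotonated so that the lactone α-carbon (future C8a) attacks the ester carbon (future C8) and the resulting cyclohexadienone enolises irreversibly to the phenoxide, so the arene forms at the right oxidation level with loss of two MeOH and no oxidant. The closest known reaction type is the Staunton–Weinreb annulation, in which a lithiated o-toluate adds to a 4-methoxy-5,6-dihydropyran-2-one and closes by Claisen condensation and loss of methanol; here the benzo-fused donor is replaced by its open-chain vinylogue 9, which carries the same nucleophilic CH2/electrophilic ester pair, and the lithium counter-ion and the irreversible LDA deprotonation before 8 is added are kept from that precedent. One ring is closed, the carbocycle C4a–C5–C6–C7–C8–C8a, by bond C4a–C5 (intermolecular conjugate addition–elimination) and bond C8a–C8 (6-exo-trig Dieckmann closure through the lactone enolate), the lactone ring being already present. No new stereocentre arises; C3 is set in step 4 and lies outside every enolate of the cascade. The step needs γ- over α-attack of 9 and 1,4- over 1,2-addition to 8: the 3-methoxy group makes the CH2 terminus the enol-ether-like nucleophilic site, α-adducts cannot cyclise and can revert, the lactone carbonyl is deactivated as a vinylogous carbonate, and the C6–C7 bond is single in 9 and in the anion of 10 so the cis geometry needed for closure is always accessible. The 6-OMe/8-OH pattern follows without any selective methylation or demethylation because the surviving methoxy is that of the donor and the phenol is its former ester carbonyl.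

Step 6
Reactants: 11 (R)-3-[11-(benzyloxy)undecyl]-8-hydroxy-6-methoxyisochroman-1-one
Product: 12 (R)-8-hydroxy-3-(11-hydroxyundecyl)-6-methoxyisochroman-1-one (CNP0140068.1)
Conditions: H2 (1 atm), 10% Pd/C, EtOAc, rt
Reagents that add atoms: none
Why: catalytic hydrogenolysis of the benzyl ether, under which the aryl lactone, the phenol and the homobenzylic C3–O bond are inert, so C3 is untouched.

**Compound list**

1 | dodecane-1,12-diol | OCCCCCCCCCCCCO | starting material
2 | 12-(benzyloxy)dodecan-1-ol | OCCCCCCCCCCCCOCc1ccccc1 | intermediate
3 | 12-(benzyloxy)dodecanal | O=CCCCCCCCCCCCOCc1ccccc1 | intermediate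
4 | methyl (E)-3-methoxybut-2-enoate | CO/C(C)=C/C(=O)OC | starting material
5 | sodium 1,3-dimethoxybuta-1,3-dien-1-olate (sodium dienolate of 4, not isolated) | C=C(OC)/C=C(\OC)[O-].[Na+] | intermediate
6 | (E)-1,3-dimethoxy-1-(trimethylsilyloxy)buta-1,3-diene (Brassard's diene) | C=C(OC)/C=C(\OC)O[Si](C)(C)C | intermediate
7 | methyl (R,E)-16-(benzyloxy)-3-methoxy-5-(trimethylsilyloxy)hexadec-2-enoate (not isolated) | COC(=O)/C=C(/OC)C[C@H](O[Si](C)(C)C)CCCCCCCCCCCOCc1ccccc1 | intermediate
8 | (R)-6-[11-(benzyloxy)undecyl]-4-methoxy-5,6-dihydro-2H-pyran-2-one | COC1=CC(=O)O[C@H](CCCCCCCCCCCOCc2ccccc2)C1 | intermediate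
9 | lithium 1,3-dimethoxybuta-1,3-dien-1-olate (lithium dienolate of 4, not isolated) | C=C(OC)/C=C(\OC)[O-].[Li+] | intermediate
10 | methyl (E)-4-[(R)-6-(11-(benzyloxy)undecyl)-2-oxo-5,6-dihydro-2H-pyran-4-yl]-3-methoxybut-2-enoate (not isolated, drawn in neutral form) | COC(=O)/C=C(/OC)CC1=CC(=O)O[C@H](CCCCCCCCCCCOCc2ccccc2)C1 | intermediate
11 | (R)-3-[11-(benzyloxy)undecyl]-8-hydroxy-6-methoxyisochroman-1-one | COc1cc(O)c2c(c1)C[C@@H](CCCCCCCCCCCOCc3ccccc3)OC2=O | intermediate
12 | (R)-8-hydroxy-3-(11-hydroxyundecyl)-6-methoxyisochroman-1-one | COc1cc(O)c2c(c1)C[C@@H](CCCCCCCCCCCO)OC2=O | target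

**Step count**

Total steps: 6. Longest linear sequence: 5 (steps 1, 2, 4, 5, 6); step 3 is a one-step side branch that supplies diene 6.

**Steps most likely to fail**

1. Step 5 (Proposed new method). The dienolate may attack through its α-carbon or at the lactone carbonyl, or act as a base and trigger E1cB opening of the dihydropyranone (which would also erase C3), so that closure to the arene does not occur. The fallback uses known chemistry and builds the arene by cycloaddition in place of the anionic annulation; it sets out from aldehyde 3 (with diene 6) and comes back at 11. Aldehyde 3 would be propargylated enantioselectively with allenylboronic acid pinacol ester under chiral BINOL-phosphoric acid catalysis (catalyst enantiomer chosen for the R alcohol) to (R)-15-(benzyloxy)pentadec-1-yn-4-ol F1. Silylation (TBSCl, imidazole, DMF) would give its TBS ether, (R)-{[15-(benzyloxy)pentadec-1-yn-4-yl]oxy}(tert-butyl)dimethylsilane F2, and carboxylation at the alkyne terminus (n-BuLi, THF, −78 °C; ClCO2Me) would give methyl (R)-16-(benzyloxy)-5-[(tert-butyldimethylsilyl)oxy]hexadec-2-ynoate F3. A thermal Diels–Alder reaction of F3 with Brassard's diene 6 (toluene, 110–130 °C), in which the diene CH2 terminus bonds to the ynoate β-carbon, followed by aromatisation with loss of methanol and desilylation of the phenol on work-up, should give methyl 6-[(R)-13-(benzyloxy)-2-[(tert-butyldimethylsilyl)oxy]tridecyl]-2-hydroxy-4-methoxybenzoate F4. TsOH·H2O in MeOH should then remove the TBS group and close the lactone to 11, which continues with step 6.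

2. Step 4. Facial selectivity or turnover of the Ti/BINOL catalyst may be poor with an unbranched long-chain aldehyde, and the acid-sensitive diene may decompose before C–C bond formation. The fallback sets the stereocentre by ketone hydrogenation and not by C–C bond formation; it sets out from 3 and comes back at 8. Roskamp homologation of 3 (ethyl diazoacetate, SnCl2 cat., CH2Cl2) would give ethyl 14-(benzyloxy)-3-oxotetradecanoate F5. Noyori hydrogenation (H2, RuCl2[(R)-BINAP] cat., EtOH) should give ethyl (R)-14-(benzyloxy)-3-hydroxytetradecanoate F6. A crossed Claisen condensation with excess lithium enolate of methyl acetate (THF, −78 to −20 °C) would give methyl (R)-16-(benzyloxy)-5-hydroxy-3-oxohexadecanoate F7. K2CO3 in MeOH followed by acidification should lactonise this to (R)-6-[11-(benzyloxy)undecyl]-4-hydroxy-5,6-dihydro-2H-pyran-2-one F8, and O-methylation (Me2SO4, K2CO3, acetone) would give 8.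

3. Step 1. Over-alkylation to the bis-benzyl ether in the statistical desymmetrisation may consume material and complicate separation. The fallback desymmetrises by monobromination; it sets out from 1 and comes back at 3, bypassing 2 and step 2. Diol 1 would be monobrominated (48% aq. HBr, toluene, reflux) to 12-bromododecan-1-ol F9. Benzylation under acidic conditions (benzyl 2,2,2-trichloroacetimidate, TfOH cat., CH2Cl2) would give [(12-bromododecyl)oxymethyl]benzene F10. Kornblum oxidation (DMSO, NaHCO3, 130 °C) would convert the primary bromide into aldehyde 3.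

**Further compounds**

F1 | step 5 | (R)-15-(benzyloxy)pentadec-1-yn-4-ol | C#CC[C@H](O)CCCCCCCCCCCOCc1ccccc1
F2 | step 5 | (R)-{[15-(benzyloxy)pentadec-1-yn-4-yl]oxy}(tert-butyl)dimethylsilane | C#CC[C@H](O[Si](C)(C)C(C)(C)C)CCCCCCCCCCCOCc1ccccc1
F3 | step 5 | methyl (R)-16-(benzyloxy)-5-[(tert-butyldimethylsilyl)oxy]hexadec-2-ynoate | COC(=O)C#CC[C@H](O[Si](C)(C)C(C)(C)C)CCCCCCCCCCCOCc1ccccc1
F4 | step 5 | methyl 6-[(R)-13-(benzyloxy)-2-[(tert-butyldimethylsilyl)oxy]tridecyl]-2-hydroxy-4-methoxybenzoate | COC(=O)c1c(O)cc(OC)cc1C[C@H](O[Si](C)(C)C(C)(C)C)CCCCCCCCCCCOCc2ccccc2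
F5 | step 4 | ethyl 14-(benzyloxy)-3-oxotetradecanoate | CCOC(=O)CC(=O)CCCCCCCCCCCOCc1ccccc1
F6 | step 4 | ethyl (R)-14-(benzyloxy)-3-hydroxytetradecanoate | CCOC(=O)C[C@H](O)CCCCCCCCCCCOCc1ccccc1
F7 | step 4 | methyl (R)-16-(benzyloxy)-5-hydroxy-3-oxohexadecanoate | COC(=O)CC(=O)C[C@H](O)CCCCCCCCCCCOCc1ccccc1
F8 | step 4 | (R)-6-[11-(benzyloxy)undecyl]-4-hydroxy-5,6-dihydro-2H-pyran-2-one | OC1=CC(=O)O[C@H](CCCCCCCCCCCOCc2ccccc2)C1
F9 | step 1 | 12-bromododecan-1-ol | OCCCCCCCCCCCCBr
F10 | step 1 | [(12-bromododecyl)oxymethyl]benzene | BrCCCCCCCCCCCCOCc1ccccc1
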